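The route rests on cutting the C4–C5 bond, the one bond shared by the ten-membered carbocycle (C1–C10) and the 4,5-oxirane. The feature exploited is that C4 is a methyl-bearing (C15) oxirane carbon next to the oxygenated C3, the retron of an α-hydroxy methyl ketone attacked by a carbanion at C5. The precursor is an acyclic C5 diphenylsulfonium salt that already holds the 1,10-oxirane, the free C3 hydroxyl and all other stereocentres. Base gives the sulfonium ylide, which adds to the lithium-chelated C4 ketone; collapse of the betaine closes carbocycle and oxirane and sets C4 and C5 in one operation.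

Key step: step 14

Remark: locants C1–C15 are those of the germacrane skeleton of the target (ring C1–C10, C14 on C10, C15 on C4, isopropenyl C11–C13 on C7); both esters are read as (Z)-2-methylbut-2-enoates (angelates). CIP letters are given for each compound's own substituents, so a letter can change (C9, C10, C4) while the spatial arrangement is kept.

Step 1
Reactants: 1 ethyl glyoxylate; 2 5-bromo-2-methylpent-2-ene
Product: 3 ethyl (2S,3R)-3-(2-bromoethyl)-2-hydroxy-4-methylpent-4-enoate
Conditions: (S)-BINOL (10 mol%), Ti(OiPr)2Br2 (10 mol%), 4 Å MS, CH2Cl2, −30 °C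
Reagents that add atoms: none
Why: Mikami glyoxylate–ene reaction: the BINOL–titanium Lewis acid shields one aldehyde face and sets C8 (2S), the alkene CH carbon (future C7) bonds to the aldehyde carbon while a methyl hydrogen is transferred to give the isopropenyl group, and the syn-selective six-membered transition state expected for trisubstituted alkenes sets C7 (3R).

Step 2
Reactants: 3 ethyl (2S,3R)-3-(2-bromoethyl)-2-hydroxy-4-methylpent-4-enoate
Product: 4 ethyl (2S,3R)-3-(2-bromoethyl)-2-(tert-butyldimethylsilyloxy)-4-methylpent-4-enoate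
Conditions: TBSOTf, 2,6-lutidine, CH2Cl2, −78 → 0 °C
Reagents that add atoms: tert-butyldimethylsilyl triflate, CC(C)(C)[Si](C)(C)OS(=O)(=O)C(F)(F)F
Why: Silylation of the secondary alcohol with a silyl triflate and a hindered pyridine base; no alkoxide is formed, so the bromide is not displaced to a tetrahydrofuran, and no stereocentre is touched.

Step 3
Reactants: 4 ethyl (2S,3R)-3-(2-bromoethyl)-2-(tert-butyldimethylsilyloxy)-4-methylpent-4-enoate
Product: 5 (2S,3R)-3-(2-bromoethyl)-2-(tert-butyldimethylsilyloxy)-4-methylpent-4-enal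
Conditions: iBu2AlH (1.1 equiv), CH2Cl2, −78 °C; aqueous potassium sodium tartrate
Reagents that add atoms: none
Why: Partial reduction of an α-silyloxy ester: the aluminium hemiacetal is stable at −78 °C and releases the aldehyde on work-up without epimerising C8.

Step 4
Reactants: 6 (S)-3-hydroxydihydrofuran-2(3H)-one
Product: 7 (S)-3-(triethylsilyloxy)dihydrofuran-2(3H)-one
Conditions: TESCl, imidazole, CH2Cl2, 0 °C
Reagents that add atoms: chlorotriethylsilane, CC[Si](Cl)(CC)CC
Why: Standard silyl ether formation on the secondary alcohol; the lactone and the C3 stereocentre (chiral pool) are untouched.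

Step 5
Reactants: 7 (S)-3-(triethylsilyloxy)dihydrofuran-2(3H)-one
Product: 8 (S)-4-hydroxy-N-methoxy-N-methyl-2-(triethylsilyloxy)butanamide
Conditions: MeNH(OMe)·HCl, iPrMgCl, THF, −20 → 0 °C; used at once
Reagents that add atoms: N,O-dimethylhydroxylamine hydrochloride, CNOC.Cl
Why: Weinreb amide formation by aminolysis of the lactone with the chloromagnesium amide; the ring opens at the acyl carbon (future C4) and frees the primary alcohol (future C1).

Step 6
Reactants: 8 (S)-4-hydroxy-N-methoxy-N-methyl-2-(triethylsilyloxy)butanamide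
Product: 9 (S)-N-methoxy-N-methyl-4-oxo-2-(triethylsilyloxy)butanamide
Conditions: Dess–Martin periodinane, NaHCO3, CH2Cl2, 0 °C → rt
Reagents that add atoms: none
Why: Dess–Martin oxidation of the primary alcohol to the aldehyde under buffered conditions that neither epimerise C3 nor eliminate the β-silyloxy group.

Step 7
Reactants: 9 (S)-N-methoxy-N-methyl-4-oxo-2-(triethylsilyloxy)butanamide; 10 ethyltriphenylphosphonium iodide
Product: 11 (2S,4Z)-5-iodo-N-methoxy-N-methyl-2-(triethylsilyloxy)hex-4-enamide
Conditions: 10, n-BuLi, THF, 0 °C; I2, −78 °C; NaN(SiMe3)2, −78 → −20 °C; then 9, −78 °C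
Reagents that add atoms: iodine, II
Why: Stork–Zhao–Smith olefination (Wittig reaction of the unstabilised α-iodo ylide Ph3P=C(I)CH3), which should give the (Z)-2-iodoalk-2-ene kinetically, with iodine cis to the chain, and so fixes the later C1=C10 geometry.

Step 8
Reactants: 5 (2S,3R)-3-(2-bromoethyl)-2-(tert-butyldimethylsilyloxy)-4-methylpent-4-enal; 11 (2S,4Z)-5-iodo-N-methoxy-N-methyl-2-(triethylsilyloxy)hex-4-enamide
Product: 12 C9 allylic alcohol (C5 Br, C8 OTBS, C9 OH, 1(10)Z-alkene, C3 OTES, C4 Weinreb amide)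
Conditions: CrCl2 (6 equiv), NiCl2 (2 mol%), DMSO, rt
Reagents that add atoms: none
Why: Nozaki–Hiyama–Kishi coupling: the alkenylchromium reagent forms with retention of alkene geometry and adds only to the aldehyde (Weinreb amide and alkyl bromide are inert), and Felkin–Anh attack anti to the C8 silyloxy group should set C9 (8,9-anti), the minor epimer being removed by chromatography.

Step 9
Reactants: 12 C9 allylic alcohol (C5 Br, C8 OTBS, C9 OH, 1(10)Z-alkene, C3 OTES, C4 Weinreb amide)
Product: 13 C9 PMB ether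
Conditions: 2-(4-methoxybenzyloxy)-4-methylquinoline, MeOTf, MgO, PhCF3, 0 °C → rt
Reagents that add atoms: 2-(4-methoxybenzyloxy)-4-methylquinoline, Cc1cc(OCc2ccc(OC)cc2)nc2ccccc12
Why: Dudley PMB transfer under neutral conditions (the N-methylated quinolinium ether is the PMB cation donor, MgO takes up the acid); the hindered allylic hydroxyl is etherified without base-induced silyl migration from C8.

Step 10
Reactants: 13 C9 PMB ether
Product: 14 C3 alcohol (α-hydroxy Weinreb amide)
Conditions: HF·pyridine, pyridine, THF, 0 °C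
Reagents that add atoms: none
Why: Buffered HF cleaves the triethylsilyl ether much faster than the hindered secondary tert-butyldimethylsilyl ether, so only the C3 hydroxyl is freed.

Step 11
Reactants: 14 C3 alcohol (α-hydroxy Weinreb amide)
Product: 15 1,10-epoxy α-hydroxy Weinreb amide
Conditions: VO(acac)2 (10 mol%), t-BuOOH (decane), CH2Cl2, 0 °C → rt
Reagents that add atoms: tert-butyl hydroperoxide, CC(C)(C)OO
Why: Vanadium-catalysed hydroxyl-directed epoxidation of a homoallylic alcohol (Mihelich chair transition state): the C3 hydroxyl delivers oxygen to C1=C10 with the amide carbon equatorial and C10 held pseudo-equatorial by allylic 1,3-strain of the (Z)-alkene, which should give the 1,3-syn oxirane on the face that is also anti to the allylic C9 ether oxygen, while syn addition keeps C9 and C2 cis and the isopropenyl group is out of reach.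

Step 12
Reactants: 15 1,10-epoxy α-hydroxy Weinreb amide
Product: 16 1,10-epoxy α-hydroxy methyl ketone (C5 bromide)
Conditions: MeMgBr (3 equiv), THF, −78 → −20 °C; NH4Cl (aq)
Reagents that add atoms: methylmagnesium bromide, C[Mg]Br
Why: Weinreb ketone synthesis: the first equivalent deprotonates the C3 hydroxyl, the chelated tetrahedral adduct stops at the methyl ketone (C15 installed), and the oxirane and primary bromide are inert at low temperature.

Step 13
Reactants: 16 1,10-epoxy α-hydroxy methyl ketone (C5 bromide)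
Product: 18 C5 diphenylsulfonium triflate, via primary iodide 17 (not isolated)
Conditions: NaI, acetone, rt; evaporate; Ph2S (10 equiv), AgOTf (1.1 equiv), CH2Cl2, 0 °C → rt, dark
Reagents that add atoms: sodium iodide, [Na+].[I-] (iodine only in 17); diphenyl sulfide, c1ccc(Sc2ccccc2)cc1; AgOTf (silver trifluoromethanesulfonate), [Ag+].[O-]S(=O)(=O)C(F)(F)F
Why: Finkelstein exchange followed by silver-assisted S-alkylation of diphenyl sulfide, the classical route to alkyldiphenylsulfonium salts; a diaryl sulfide is used so that the salt has α-hydrogens only at C5.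

Step 14
Reactants: 18 C5 diphenylsulfonium triflate
Product: 21 (1R,3S,4R,5S,7R,8S,9S,10R)-8-(tert-butyldimethylsilyloxy)-1,10:4,5-diepoxy-9-(4-methoxybenzyloxy)germacr-11-en-3-ol, via lithium alkoxide sulfonium ylide 19 (not isolated), via ten-membered betaine 20 (not isolated)
Conditions: LiN(SiMe3)2 (2.1 equiv), THF, 0.5 mM, −78 → −30 °C; NH4Cl (aq)
Reagents that add atoms: none
Why: Proposed new method: LiN(SiMe3)2 first makes the C3 lithium alkoxide and then removes a C5 proton (the only hydrogens α to sulfur, both other groups being phenyl), giving the unstabilised sulfonium ylide 19, whose carbanion adds to the C4 ketone in a 10-exo-trig closure of the carbocycle (betaine 20); rotation to the anti-periplanar O–C4–C5–S arrangement then lets the C4 alkoxide expel Ph2S in a 3-exo-tet SN2 closure of the oxirane with inversion at C5. The closest known reaction type is the Corey–Chaykovsky epoxidation of ketones with alkyldiphenylsulfonium ylides and its intramolecular version (epoxy-annulation of keto sulfonium salts to five- to seven-membered rings); closure of a ten-membered carbocycle in this way is not established. C4 is set by the five-membered lithium chelate between the C3 alkoxide and the ketone oxygen, which makes C5 attack the carbonyl face opposite C2 (Cram-chelate sense) and gives the threo C3–O/C4–O relationship. C5 is set in the same transition state: the solvated lithium fills the sector between the carbonyl oxygen and C3, so the ylide hydrogen points there, the SPh2 group sits between the oxygen and the C15 methyl, and C6 lies anti to the carbonyl oxygen, which after rotation and closure places C6 cis to C3 on the oxirane. The step needs ylide formation to beat ketone enolisation (the cationic sulfonium carries the most acidic C–H and the adjacent alkoxide disfavours a second negative charge at C15), cyclisation to beat oligomerisation (high dilution, chain preorganised by the cis-oxirane and four substituted carbons) and no electrophile within five- or six-ring reach of C5 (the C8 and C9 oxygens are ethers, not esters).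

Step 15
Reactants: 21 (1R,3S,4R,5S,7R,8S,9S,10R)-8-(tert-butyldimethylsilyloxy)-1,10:4,5-diepoxy-9-(4-methoxybenzyloxy)germacr-11-en-3-ol
Product: 22 (1R,3S,4R,5S,7R,8S,9S,10R)-1,10:4,5-diepoxy-9-(4-methoxybenzyloxy)germacr-11-ene-3,8-diol
Conditions: Bu4NF, AcOH (1:1), THF, 0 °C → rt
Reagents that add atoms: none
Why: Fluoride-induced cleavage of the silyl ether (Si–F bond formation); acetic acid buffering avoids alkoxide-induced oxirane migration, and the PMB ether is untouched.

Step 16
Reactants: 22 (1R,3S,4R,5S,7R,8S,9S,10R)-1,10:4,5-diepoxy-9-(4-methoxybenzyloxy)germacr-11-ene-3,8-diol; 23 angelic acid (two equivalents are built into the product)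
Product: 24 (1R,3S,4S,5S,7R,8S,9S,10R)-1,10:4,5-diepoxy-9-(4-methoxybenzyloxy)germacr-11-ene-3,8-diyl bis[(Z)-2-methylbut-2-enoate]
Conditions: 23 (3 equiv), 2,4,6-trichlorobenzoyl chloride (3 equiv), Et3N (6 equiv), toluene, rt; then 22, 80 °C
Reagents that add atoms: angelic acid (the second equivalent of 23), C/C=C(/C)C(=O)O
Why: Yamaguchi-type esterification in which each of the two free secondary hydroxyls (C3 and C8) takes one angeloyl group from the mixed angelic 2,4,6-trichlorobenzoic anhydride, so that two molecules of 23 are incorporated, without a nucleophilic catalyst, conditions known to transfer the (Z)-acyl group without isomerisation to the tiglate, while C9 stays protected.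

Step 17
Reactants: 24 (1R,3S,4S,5S,7R,8S,9S,10R)-1,10:4,5-diepoxy-9-(4-methoxybenzyloxy)germacr-11-ene-3,8-diyl bis[(Z)-2-methylbut-2-enoate]
Product: 25 CNP0304877.1, (1R,3S,4S,5S,7R,8S,9S,10S)-1,10:4,5-diepoxy-9-hydroxygermacr-11-ene-3,8-diyl bis[(Z)-2-methylbut-2-enoate]
Conditions: DDQ, CH2Cl2/pH 7 phosphate buffer, 0 °C → rt
Reagents that add atoms: none
Why: Oxidative PMB ether cleavage (hydride abstraction by DDQ, hydrolysis of the oxocarbenium ion) under buffered neutral conditions that should leave the oxiranes, the angelates and the isopropenyl group untouched and avoid acyl migration from C8 to C9.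

Compound list
1 | ethyl glyoxylate (ethyl 2-oxoacetate) | O=CC(=O)OCC | starting material
2 | 5-bromo-2-methylpent-2-ene | CC(C)=CCCBr | starting material
3 | ethyl (2S,3R)-3-(2-bromoethyl)-2-hydroxy-4-methylpent-4-enoate | BrCC[C@H](C(C)=C)[C@H](O)C(=O)OCC | intermediate
4 | ethyl (2S,3R)-3-(2-bromoethyl)-2-(tert-butyldimethylsilyloxy)-4-methylpent-4-enoate | BrCC[C@H](C(C)=C)[C@H](O[Si](C)(C)C(C)(C)C)C(=O)OCC | intermediate
5 | (2S,3R)-3-(2-bromoethyl)-2-(tert-butyldimethylsilyloxy)-4-methylpent-4-enal | BrCC[C@H](C(C)=C)[C@H](O[Si](C)(C)C(C)(C)C)C=O | intermediate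
6 | (S)-3-hydroxydihydrofuran-2(3H)-one ((S)-α-hydroxy-γ-butyrolactone) | O=C1OCC[C@@H]1O | starting material
7 | (S)-3-(triethylsilyloxy)dihydrofuran-2(3H)-one | O=C1OCC[C@@H]1O[Si](CC)(CC)CC | intermediate
8 | (S)-4-hydroxy-N-methoxy-N-methyl-2-(triethylsilyloxy)butanamide | OCC[C@H](O[Si](CC)(CC)CC)C(=O)N(C)OC | intermediate
9 | (S)-N-methoxy-N-methyl-4-oxo-2-(triethylsilyloxy)butanamide | O=CC[C@H](O[Si](CC)(CC)CC)C(=O)N(C)OC | intermediate
10 | ethyltriphenylphosphonium iodide | CC[P+](c1ccccc1)(c1ccccc1)c1ccccc1.[I-] | starting material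
11 | (2S,4Z)-5-iodo-N-methoxy-N-methyl-2-(triethylsilyloxy)hex-4-enamide | C/C(I)=C/C[C@H](O[Si](CC)(CC)CC)C(=O)N(C)OC | intermediate
12 | C9 allylic alcohol; (2S,4Z,6R,7S,8R)-10-bromo-7-(tert-butyldimethylsilyloxy)-6-hydroxy-N-methoxy-N,5-dimethyl-8-(prop-1-en-2-yl)-2-(triethylsilyloxy)dec-4-enamide | BrCC[C@H](C(C)=C)[C@H](O[Si](C)(C)C(C)(C)C)[C@H](O)/C(C)=C\C[C@H](O[Si](CC)(CC)CC)C(=O)N(C)OC | intermediate
13 | C9 PMB ether; (2S,4Z,6R,7S,8R)-10-bromo-7-(tert-butyldimethylsilyloxy)-N-methoxy-6-(4-methoxybenzyloxy)-N,5-dimethyl-8-(prop-1-en-2-yl)-2-(triethylsilyloxy)dec-4-enamide | BrCC[C@H](C(C)=C)[C@H](O[Si](C)(C)C(C)(C)C)[C@H](OCc1ccc(OC)cc1)/C(C)=C\C[C@H](O[Si](CC)(CC)CC)C(=O)N(C)OC | intermediate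
14 | C3 alcohol; (2S,4Z,6R,7S,8R)-10-bromo-7-(tert-butyldimethylsilyloxy)-2-hydroxy-N-methoxy-6-(4-methoxybenzyloxy)-N,5-dimethyl-8-(prop-1-en-2-yl)dec-4-enamide | BrCC[C@H](C(C)=C)[C@H](O[Si](C)(C)C(C)(C)C)[C@H](OCc1ccc(OC)cc1)/C(C)=C\C[C@H](O)C(=O)N(C)OC | intermediate
15 | 1,10-epoxy α-hydroxy Weinreb amide; (2S)-3-[(2R,3R)-3-{(1S,2S,3R)-5-bromo-2-(tert-butyldimethylsilyloxy)-1-(4-methoxybenzyloxy)-3-(prop-1-en-2-yl)pentyl}-3-methyloxiran-2-yl]-2-hydroxy-N-methoxy-N-methylpropanamide | BrCC[C@H](C(C)=C)[C@H](O[Si](C)(C)C(C)(C)C)[C@H](OCc1ccc(OC)cc1)[C@]1(C)O[C@@H]1C[C@H](O)C(=O)N(C)OC | intermediate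
16 | 1,10-epoxy α-hydroxy methyl ketone (C5 bromide); (3S)-4-[(2R,3R)-3-{(1S,2S,3R)-5-bromo-2-(tert-butyldimethylsilyloxy)-1-(4-methoxybenzyloxy)-3-(prop-1-en-2-yl)pentyl}-3-methyloxiran-2-yl]-3-hydroxybutan-2-one | BrCC[C@H](C(C)=C)[C@H](O[Si](C)(C)C(C)(C)C)[C@H](OCc1ccc(OC)cc1)[C@]1(C)O[C@@H]1C[C@H](O)C(C)=O | intermediate
17 | primary iodide; 5-iodo analogue of 16 with the same configuration | ICC[C@H](C(C)=C)[C@H](O[Si](C)(C)C(C)(C)C)[C@H](OCc1ccc(OC)cc1)[C@]1(C)O[C@@H]1C[C@H](O)C(C)=O | intermediate
18 | C5 diphenylsulfonium triflate; [(3R,4S,5S)-4-(tert-butyldimethylsilyloxy)-5-{(2R,3R)-3-[(2S)-2-hydroxy-3-oxobutyl]-2-methyloxiran-2-yl}-5-(4-methoxybenzyloxy)-3-(prop-1-en-2-yl)pentyl]diphenylsulfonium trifluoromethanesulfonate | c1ccccc1[S+](c1ccccc1)CC[C@H](C(C)=C)[C@H](O[Si](C)(C)C(C)(C)C)[C@H](OCc1ccc(OC)cc1)[C@]1(C)O[C@@H]1C[C@H](O)C(C)=O.[O-]S(=O)(=O)C(F)(F)F | intermediate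
19 | lithium alkoxide sulfonium ylide (C3 lithium alkoxide, C5 ylide carbon of 18) | c1ccccc1[S+](c1ccccc1)[CH-]C[C@H](C(C)=C)[C@H](O[Si](C)(C)C(C)(C)C)[C@H](OCc1ccc(OC)cc1)[C@]1(C)O[C@@H]1C[C@H]([O-])C(C)=O.[Li+] | intermediate
20 | ten-membered betaine (C4–C5 bond formed; C4 alkoxide, C5 diphenylsulfonium, C3 lithium alkoxide; 4R,5R) | C=C(C)[C@H]1C[C@@H]([S+](c2ccccc2)c2ccccc2)[C@](C)([O-])[C@@H]([O-])C[C@H]2O[C@@]2(C)[C@@H](OCc2ccc(OC)cc2)[C@H]1O[Si](C)(C)C(C)(C)C.[Li+] | intermediate
21 | (1R,3S,4R,5S,7R,8S,9S,10R)-8-(tert-butyldimethylsilyloxy)-1,10:4,5-diepoxy-9-(4-methoxybenzyloxy)germacr-11-en-3-ol | C=C(C)[C@H]1C[C@@H]2O[C@]2(C)[C@@H](O)C[C@H]2O[C@@]2(C)[C@@H](OCc2ccc(OC)cc2)[C@H]1O[Si](C)(C)C(C)(C)C | intermediate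
22 | (1R,3S,4R,5S,7R,8S,9S,10R)-1,10:4,5-diepoxy-9-(4-methoxybenzyloxy)germacr-11-ene-3,8-diol | C=C(C)[C@H]1C[C@@H]2O[C@]2(C)[C@@H](O)C[C@H]2O[C@@]2(C)[C@@H](OCc2ccc(OC)cc2)[C@H]1O | intermediate
23 | angelic acid, (Z)-2-methylbut-2-enoic acid | C/C=C(/C)C(=O)O | starting material
24 | (1R,3S,4S,5S,7R,8S,9S,10R)-1,10:4,5-diepoxy-9-(4-methoxybenzyloxy)germacr-11-ene-3,8-diyl bis[(Z)-2-methylbut-2-enoate] | C=C(C)[C@H]1C[C@@H]2O[C@]2(C)[C@@H](OC(=O)/C(C)=C\C)C[C@H]2O[C@@]2(C)[C@@H](OCc2ccc(OC)cc2)[C@H]1OC(=O)/C(C)=C\C | intermediate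
25 | CNP0304877.1, (1R,3S,4S,5S,7R,8S,9S,10S)-1,10:4,5-diepoxy-9-hydroxygermacr-11-ene-3,8-diyl bis[(Z)-2-methylbut-2-enoate] | C=C(C)[C@H]1C[C@@H]2O[C@]2(C)[C@@H](OC(=O)/C(C)=C\C)C[C@H]2O[C@@]2(C)[C@@H](O)[C@H]1OC(=O)/C(C)=C\C | target

Total step count: 17. Longest linear sequence: 14 steps (6 → 25, steps 4–7 and 8–17); the other branch (1 → 25) is 13 steps.

Steps most likely to fail

Step 14 (key step). What may go wrong: oligomerisation instead of ten-membered ring closure, loss of the ylide by β-elimination to a C5=C6 alkene before it cyclises, or poor control of the C5 configuration so that C6 ends up trans to C3 on the oxirane. The fallback uses only known reaction types. It sets out from 16: heating with PPh3 in MeCN should give the C5 triphenylphosphonium bromide F1. Treatment with KN(SiMe3)2 (2.1 equiv) in toluene at high dilution would close the ring by an intramolecular Wittig olefination to the (4Z)-cyclodecenol F2. Unstabilised ylides and α-oxygenated methyl ketones are known to give the (Z)-trisubstituted alkene with the oxygenated carbon cis to the ylide chain. Epoxidation with mCPBA (1.0 equiv, NaHCO3, CH2Cl2, −20 °C) then returns to the route at 21. It is directed by the allylic C3 hydroxyl and should be threo-selective through allylic 1,3-strain in the (Z)-allylic alcohol, and the trisubstituted alkene should react faster than the isopropenyl group.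

Step 13. What may go wrong: during silver-assisted ionisation the C8 silyl ether oxygen (five-ring) or the C9 PMB ether oxygen (six-ring) takes part and closes a cyclic ether, or the silver salt opens the 1,10-oxirane. The fallback avoids any cationic character at C5. It sets out from 16: PhSH, Cs2CO3, DMF, 0 °C should give the C5 phenyl sulfide F3 by SN2 displacement. Copper-catalysed S-arylation with diphenyliodonium triflate (Cu(OAc)2, 5 mol%, 1,2-dichloroethane, 80 °C) then gives the sulfonium triflate and returns to the route at 18.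

Step 16. What may go wrong: incomplete acylation of two hindered secondary hydroxyls (C3 next to the quaternary oxirane carbon), and isomerisation of the angeloyl group to the tigloyl (E) isomer under forcing conditions. The fallback builds the double bonds on the ester. It sets out from 22: acylation with 2-[bis(2,2,2-trifluoroethoxy)phosphoryl]propanoic acid (EDC·HCl, DMAP, CH2Cl2) should give the bis(phosphonopropionate) F4. Still–Gennari olefination with acetaldehyde (KN(SiMe3)2, 18-crown-6, THF, −78 °C) then forms both (Z)-2-methylbut-2-enoates and returns to the route at 24.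

Further compounds
F1 | step 14 | C5 triphenylphosphonium bromide of the 1,10-epoxy α-hydroxy methyl ketone (configuration as in 16) | c1ccccc1[P+](c1ccccc1)(c1ccccc1)CC[C@H](C(C)=C)[C@H](O[Si](C)(C)C(C)(C)C)[C@H](OCc1ccc(OC)cc1)[C@]1(C)O[C@@H]1C[C@H](O)C(C)=O.[Br-]
F2 | step 14 | (1R,3S,4Z,7R,8S,9S,10R)-8-(tert-butyldimethylsilyloxy)-1,10-epoxy-9-(4-methoxybenzyloxy)germacra-4,11-dien-3-ol | C=C(C)[C@H]1C/C=C(C)\[C@@H](O)C[C@H]2O[C@@]2(C)[C@@H](OCc2ccc(OC)cc2)[C@H]1O[Si](C)(C)C(C)(C)C
F3 | step 13 | C5 phenyl sulfide of the 1,10-epoxy α-hydroxy methyl ketone (configuration as in 16) | c1ccccc1SCC[C@H](C(C)=C)[C@H](O[Si](C)(C)C(C)(C)C)[C@H](OCc1ccc(OC)cc1)[C@]1(C)O[C@@H]1C[C@H](O)C(C)=O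
F4 | step 16 | 3,8-bis{2-[bis(2,2,2-trifluoroethoxy)phosphoryl]propanoate} of diol 22 (mixture of epimers at the two phosphonate-bearing carbons) | C=C(C)[C@H]1C[C@@H]2O[C@]2(C)[C@@H](OC(=O)C(C)P(=O)(OCC(F)(F)F)OCC(F)(F)F)C[C@H]2O[C@@]2(C)[C@@H](OCc2ccc(OC)cc2)[C@H]1OC(=O)C(C)P(=O)(OCC(F)(F)F)OCC(F)(F)F
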